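**Retrosynthetic overview**
- The C14/C15 acetates come last; the 13S,14R pair comes from hydroxyl-directed asymmetric epoxidation of an E-allylic alcohol, then hydrolysis with inversion at C13.
- The C17 methyl and the C7–C8 alkene come from a C8 ketone (kinetic enol triflate, methyl cross-coupling).
- Ring B is made last, by a one-carbon ring expansion of a trans-fused cyclopentanone: the side-chain carbon C9 is inserted between C8 and the quaternary C10 by a 1,2-shift of C10, which also joins core and side chain.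
- The trans-hydrindanone comes from 2-methylcyclopent-2-enone: asymmetric conjugate addition (C5) and enolate allylation (C10), then radical 6-endo closure of ring A, which creates the C4 gem-dimethyl carbon.
- The side chain comes from pent-4-yn-1-ol (carboalumination/hydroxymethylation sets the E-alkene). Ring order: purchased five-membered ring, then ring A, then ring B by expansion.

Numbering: labdane numbering is used for the bicyclic compounds (C1–C10 decalin, C11–C16 side chain, C17 on C8, C18/C19 on C4, C20 on C10).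
Assumption: 2 is used as an ether solution.

**Step 1**
Reactants: 1 2-methylcyclopent-2-en-1-one; 2 isopropenylmagnesium bromide; 3 allyl bromide
Product: 5 (2R,3R)-2-methyl-2-(prop-2-en-1-yl)-3-(prop-1-en-2-yl)cyclopentan-1-one, via magnesium enolate 4 (not isolated)
Conditions: CuBr·SMe2 (5 mol %), the Josiphos ligand 1-[2-(dicyclohexylphosphino)ferrocenyl]ethyldiphenylphosphine (6 mol %, the enantiomer that gives (3R)-4), t-BuOMe, −78 °C; then 3, DMPU, −78 → 0 °C
Reagents that add atoms: none
Why: Copper-catalysed asymmetric conjugate addition of the Grignard reagent sets C5 under ligand control (3R), and C-allylation of the regiodefined magnesium enolate anti to the isopropenyl group sets the quaternary C10 (2R) with allyl trans to isopropenyl.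

**Step 2**
Reactants: 5 (2R,3R)-2-methyl-2-(prop-2-en-1-yl)-3-(prop-1-en-2-yl)cyclopentan-1-one
Product: 6 (3aR,7aR)-4,4,7a-trimethyloctahydro-1H-inden-1-one
Conditions: Mn(dpm)3 (10 mol %), PhSiH3, t-BuOOH, i-PrOH (0.01 M), 23 °C
Reagents that add atoms: none
Why: Mukaiyama-type metal-hydride hydrogen-atom transfer picks the 1,1-disubstituted alkene, and the tertiary C4 radical closes 6-endo onto the allyl terminus (5-exo would give a strained trans-bicyclo[3.3.0]octane) before the secondary radical is capped by hydrogen (reductive radical cyclisation); the trans ring fusion is inherited from step 1 and no new stereocentre arises.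

**Step 3**
Reactants: 7 pent-4-yn-1-ol
Product: 8 pent-4-yn-1-yl 2,4,6-triisopropylbenzoate
Conditions: 2,4,6-triisopropylbenzoic acid, PPh3, DIAD, THF, 0 → 23 °C
Reagents that add atoms: 2,4,6-triisopropylbenzoic acid CC(C)c1cc(C(C)C)c(C(O)=O)c(C(C)C)c1
Why: Mitsunobu esterification of the primary alcohol installs the hindered aryl ester that later directs α-lithiation and acts as the nucleofuge; no stereocentre is involved.

**Step 4**
Reactants: 8 pent-4-yn-1-yl 2,4,6-triisopropylbenzoate
Product: 12 (E)-6-hydroxy-4-methylhex-4-en-1-yl 2,4,6-triisopropylbenzoate, via alkenylalane 9 (not isolated), via lithium alkenylaluminate 10 (not isolated), via lithium alkoxyaluminate 11 (not isolated)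
Conditions: Me3Al, Cp2ZrCl2 (20 mol %), CH2Cl2, 0 → 23 °C; n-BuLi, THF, −78 °C; (CH2O)n, −78 → 23 °C; aq. HCl
Reagents that add atoms: trimethylaluminium C[Al](C)C; formaldehyde (from paraformaldehyde) C=O
Why: Negishi zirconium-catalysed syn-carboalumination puts methyl on the internal and aluminium on the terminal alkyne carbon, and hydroxymethylation of the derived aluminate with retention fixes the E-trisubstituted alkene.

**Step 5**
Reactants: 12 (E)-6-hydroxy-4-methylhex-4-en-1-yl 2,4,6-triisopropylbenzoate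
Product: 13 (E)-4-methyl-6-(triethylsilyloxy)hex-4-en-1-yl 2,4,6-triisopropylbenzoate
Conditions: Et3SiCl, imidazole, CH2Cl2, 0 °C
Reagents that add atoms: chlorotriethylsilane CC[Si](Cl)(CC)CC
Why: Standard silyl ether formation gives a group that survives s-BuLi, KN(SiMe3)2 and MeMgBr and is removed by the acidic work-up of step 8.

**Step 6**
Reactants: 13 (E)-4-methyl-6-(triethylsilyloxy)hex-4-en-1-yl 2,4,6-triisopropylbenzoate; 6 (3aR,7aR)-4,4,7a-trimethyloctahydro-1H-inden-1-one
Product: 17 (5R,9S,10R,13E)-15-(triethylsilyloxy)-17-norlabd-13-en-8-one, via lithiated benzoate 14 (not isolated), via lithium alkoxide adduct 15 (not isolated), via C9-epimeric ketone 16 (not isolated)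
Conditions: 13, s-BuLi, TMEDA, Et2O, −78 °C; then 6, −78 °C; MgBr2·OEt2, −78 → 35 °C; DBU, 23 °C
Reagents that add atoms: none
Why: Proposed new method: one-carbon ring expansion of a ketone by an α-oxy carbenoid with a carboxylate nucleofuge – the α-lithiated hindered benzoate adds to C8 of 6 (a known reaction of such dipole-stabilised carbanions), MgBr2 turns the alkoxide into a chelated magnesium alkoxide that is a poor nucleophile (no epoxide) but still pushes, the Lewis-acid-bound carboxylate leaves from C9 as the anti-periplanar, more electron-rich quaternary C10 migrates from C8 to C9 with retention at C10 (this forms the C9–C10 bond and ring B and leaves the carbonyl at C8), acyl transfer is blocked by the two ortho isopropyl groups, and DBU then equilibrates the α-stereocentre C9 to the equatorial 9S epimer (side chain cis to C20); closest known reaction types: the semipinacol shift of β-sulfonyloxy alcohols under aluminium alkyls (Tsuchihashi–Suzuki), the magnesium halohydrin ring enlargement (Sisti) and the 1,2-metallate shift of lithiated benzoates on boron.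

**Step 7**
Reactants: 17 (5R,9S,10R,13E)-15-(triethylsilyloxy)-17-norlabd-13-en-8-one
Product: 19 (5R,9S,10R,13E)-15-(triethylsilyloxy)-17-norlabda-7,13-dien-8-yl trifluoromethanesulfonate, via potassium enolate 18 (not isolated)
Conditions: KN(SiMe3)2, THF, −78 °C; PhNTf2, −78 → 0 °C
Reagents that add atoms: N-phenylbis(trifluoromethanesulfonimide) O=S(=O)(N(c1ccccc1)S(=O)(=O)C(F)(F)F)C(F)(F)F
Why: Kinetic deprotonation by the bulky amide at the C7 methylene (the C9 methine is shielded by the quaternary C10 and the side chain) and O-sulfonylation give the C7–C8 enol triflate regioselectively without touching C9.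

**Step 8**
Reactants: 19 (5R,9S,10R,13E)-15-(triethylsilyloxy)-17-norlabda-7,13-dien-8-yl trifluoromethanesulfonate
Product: 21 (5R,9R,10R,13E)-labda-7,13-dien-15-ol, via silyl ether 20 (not isolated)
Conditions: MeMgBr, Fe(acac)3 (5 mol %), THF/NMP, −30 → 0 °C; then 1 M HCl, THF, 23 °C
Reagents that add atoms: methylmagnesium bromide C[Mg]Br
Why: Iron-catalysed Kumada-type cross-coupling of the alkenyl triflate with MeMgBr puts C17 on C8 with the double bond fixed at C7–C8, and dilute acid then hydrolyses the silyl ether; C9 is not affected.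

**Step 9**
Reactants: 21 (5R,9R,10R,13E)-labda-7,13-dien-15-ol
Product: 22 (5R,9R,10R,13R,14R)-13,14-epoxylabd-7-en-15-ol
Conditions: Ti(OiPr)4 (10 mol %), D-(−)-diethyl tartrate (12 mol %), t-BuOOH, 4 Å MS, CH2Cl2, −20 °C
Reagents that add atoms: tert-butyl hydroperoxide CC(C)(C)OO
Why: Sharpless asymmetric epoxidation: the titanium tartrate binds the allylic hydroxyl, so only the C13–C14 alkene reacts, and D-(−)-tartrate delivers oxygen to the face that gives the 13R,14R epoxide (reagent control, as for geraniol); the C7–C8 alkene is untouched.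

**Step 10**
Reactants: 22 (5R,9R,10R,13R,14R)-13,14-epoxylabd-7-en-15-ol
Product: 23 (5R,9R,10R,13S,14R)-labd-7-ene-13,14,15-triol
Conditions: HClO4 (5 mol %), THF/H2O 3:1, 0 → 23 °C
Reagents that add atoms: water O
Why: Acid-catalysed epoxide hydrolysis: water opens the protonated epoxide at the tertiary C13 with inversion (13R → 13S) while C14 keeps its C–O bond, giving the anti 13S,14R triol.

**Step 11**
Reactants: 23 (5R,9R,10R,13S,14R)-labd-7-ene-13,14,15-triol
Product: 24 (5R,9R,10R,13S,14R)-13-hydroxylabd-7-ene-14,15-diyl diacetate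
Conditions: Ac2O, pyridine, CH2Cl2, 0 → 23 °C
Reagents that add atoms: acetic anhydride CC(=O)OC(C)=O
Why: Acylation of the primary and secondary hydroxyls under mild conditions; the tertiary C13 hydroxyl does not react and no stereocentre is touched.

**Compound list**
1 | 2-methylcyclopent-2-en-1-one | CC1=CCCC1=O | starting material
2 | isopropenylmagnesium bromide (prop-1-en-2-ylmagnesium bromide) | CC(=C)[Mg]Br | starting material
3 | allyl bromide (3-bromoprop-1-ene) | C=CCBr | starting material
4 | bromomagnesium (3R)-2-methyl-3-(prop-1-en-2-yl)cyclopent-1-en-1-olate | CC(=C)[C@H]1CCC(O[Mg]Br)=C1C | intermediate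
5 | (2R,3R)-2-methyl-2-(prop-2-en-1-yl)-3-(prop-1-en-2-yl)cyclopentan-1-one (allyl trans to isopropenyl) | O=C1CC[C@H](C(C)=C)[C@@]1(C)CC=C | intermediate
6 | (3aR,7aR)-4,4,7a-trimethyloctahydro-1H-inden-1-one (trans-fused) | O=C1CC[C@@H]2C(C)(C)CCC[C@@]12C | intermediate
7 | pent-4-yn-1-ol | C#CCCCO | starting material
8 | pent-4-yn-1-yl 2,4,6-triisopropylbenzoate | O=C(OCCCC#C)c1c(C(C)C)cc(C(C)C)cc1C(C)C | intermediate
9 | dimethyl[(E)-2-methyl-5-(2,4,6-triisopropylbenzoyloxy)pent-1-en-1-yl]alane | C[Al](C)/C=C(\C)CCCOC(=O)c1c(C(C)C)cc(C(C)C)cc1C(C)C | intermediate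
10 | lithium butyl(dimethyl)[(E)-2-methyl-5-(2,4,6-triisopropylbenzoyloxy)pent-1-en-1-yl]aluminate | [Li+].CCCC[Al-](C)(C)/C=C(\C)CCCOC(=O)c1c(C(C)C)cc(C(C)C)cc1C(C)C | intermediate
11 | lithium butyl(dimethyl)[(E)-3-methyl-6-(2,4,6-triisopropylbenzoyloxy)hex-2-en-1-olato]aluminate | [Li+].CCCC[Al-](C)(C)OC/C=C(\C)CCCOC(=O)c1c(C(C)C)cc(C(C)C)cc1C(C)C | intermediate
12 | (E)-6-hydroxy-4-methylhex-4-en-1-yl 2,4,6-triisopropylbenzoate | O=C(OCCC/C(C)=C/CO)c1c(C(C)C)cc(C(C)C)cc1C(C)C | intermediate
13 | (E)-4-methyl-6-(triethylsilyloxy)hex-4-en-1-yl 2,4,6-triisopropylbenzoate | O=C(OCCC/C(C)=C/CO[Si](CC)(CC)CC)c1c(C(C)C)cc(C(C)C)cc1C(C)C | intermediate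
14 | (E)-1-lithio-4-methyl-6-(triethylsilyloxy)hex-4-en-1-yl 2,4,6-triisopropylbenzoate (racemic at the lithiated carbon) | [Li]C(CC/C(C)=C/CO[Si](CC)(CC)CC)OC(=O)c1c(C(C)C)cc(C(C)C)cc1C(C)C | intermediate
15 | lithium alkoxide of (E)-1-[(3aR,7aR)-1-hydroxy-4,4,7a-trimethyloctahydro-1H-inden-1-yl]-4-methyl-6-(triethylsilyloxy)hex-4-en-1-yl 2,4,6-triisopropylbenzoate (mixture at the two new carbinol carbons) | [Li]OC1(C(CC/C(C)=C/CO[Si](CC)(CC)CC)OC(=O)c3c(C(C)C)cc(C(C)C)cc3C(C)C)CC[C@@H]2C(C)(C)CCC[C@@]12C | intermediate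
16 | (5R,10R,13E)-15-(triethylsilyloxy)-17-norlabd-13-en-8-one as a mixture of C9 epimers | CC[Si](CC)(CC)OC/C=C(\C)CCC1C(=O)CC[C@@H]2C(C)(C)CCC[C@@]12C | intermediate
17 | (5R,9S,10R,13E)-15-(triethylsilyloxy)-17-norlabd-13-en-8-one (trans-decalin, side chain at C9 cis to the C10 methyl) | CC[Si](CC)(CC)OC/C=C(\C)CC[C@@H]1C(=O)CC[C@@H]2C(C)(C)CCC[C@@]12C | intermediate
18 | potassium (5R,9S,10R,13E)-15-(triethylsilyloxy)-17-norlabda-7,13-dien-8-olate | CC[Si](CC)(CC)OC/C=C(\C)CC[C@@H]1C(O[K])=CC[C@@H]2C(C)(C)CCC[C@@]12C | intermediate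
19 | (5R,9S,10R,13E)-15-(triethylsilyloxy)-17-norlabda-7,13-dien-8-yl trifluoromethanesulfonate | CC[Si](CC)(CC)OC/C=C(\C)CC[C@@H]1C(OS(=O)(=O)C(F)(F)F)=CC[C@@H]2C(C)(C)CCC[C@@]12C | intermediate
20 | triethyl{[(5R,9R,10R,13E)-labda-7,13-dien-15-yl]oxy}silane | CC[Si](CC)(CC)OC/C=C(\C)CC[C@@H]1C(C)=CC[C@@H]2C(C)(C)CCC[C@@]12C | intermediate
21 | (5R,9R,10R,13E)-labda-7,13-dien-15-ol (ent-labdane series) | OC/C=C(\C)CC[C@@H]1C(C)=CC[C@@H]2C(C)(C)CCC[C@@]12C | intermediate
22 | (5R,9R,10R,13R,14R)-13,14-epoxylabd-7-en-15-ol | OC[C@H]1O[C@]1(C)CC[C@@H]2C(C)=CC[C@@H]3C(C)(C)CCC[C@@]23C | intermediate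
23 | (5R,9R,10R,13S,14R)-labd-7-ene-13,14,15-triol | OC[C@@H](O)[C@@](C)(O)CC[C@@H]1C(C)=CC[C@@H]2C(C)(C)CCC[C@@]12C | intermediate
24 | (5R,9R,10R,13S,14R)-13-hydroxylabd-7-ene-14,15-diyl diacetate (CNP0545929.1) | CC(=O)OC[C@@H](OC(C)=O)[C@@](C)(O)CC[C@@H]1C(C)=CC[C@@H]2C(C)(C)CCC[C@@]12C | target

**Step count**
Total: 11 steps. Longest linear sequence: 9 steps (7 → 24, steps 3 to 11); the core branch from 1 is 8 steps.

**Steps most likely to fail**

Step 6 (the new ring expansion). The lithiated benzoate may enolise 6, the alkoxide may close to an epoxide, or the C7 methylene may migrate instead of C10. The fallback uses known chemistry, sets out from the adduct 15 (made from 6 and 13 as in step 6) and comes back at 17. Quench 15 with aqueous NH4Cl and isolate the hydroxy benzoate (E)-1-[(3aR,7aR)-1-hydroxy-4,4,7a-trimethyloctahydro-1H-inden-1-yl]-4-methyl-6-(triethylsilyloxy)hex-4-en-1-yl 2,4,6-triisopropylbenzoate F1. LiAlH4 (THF, 65 °C) cleaves the hindered ester and gives the diol (E)-1-[(3aR,7aR)-1-hydroxy-4,4,7a-trimethyloctahydro-1H-inden-1-yl]-4-methyl-6-(triethylsilyloxy)hex-4-en-1-ol F2. MsCl and Et3N (CH2Cl2, −20 °C) sulfonate only the secondary hydroxyl and give the mesylate (E)-1-[(3aR,7aR)-1-hydroxy-4,4,7a-trimethyloctahydro-1H-inden-1-yl]-4-methyl-6-(triethylsilyloxy)hex-4-en-1-yl methanesulfonate F3. Et3Al (CH2Cl2, −78 → 0 °C) then brings about the established semipinacol shift of a β-mesyloxy alcohol to the ketone 16, and DBU gives 17.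

Step 2. The tertiary radical may be reduced to an isopropyl group before it cyclises, or it may close 5-exo. The fallback sets out from 5 and comes back at 6. Dry HCl (CH2Cl2, −78 °C) adds in the Markovnikov sense to the isopropenyl group only and gives the tertiary chloride (2R,3S)-3-(2-chloropropan-2-yl)-2-methyl-2-(prop-2-en-1-yl)cyclopentan-1-one F4. Slow addition of Bu3SnH with AIBN (benzene, 80 °C, 0.005 M) generates the same radical in a chain with a low hydride concentration, so that 6-endo closure to 6 can win.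

Step 1. An sp2 Grignard reagent may give a low enantiomer ratio with the copper/ferrocenyl diphosphine catalyst. The fallback replaces asymmetric catalysis by resolution, sets out from 1 and comes back at 6. Run the addition and allylation with CuBr·SMe2 alone (THF, −40 °C; then 3, DMPU). Besides 4 and 5 this gives their mirror images, the enolate bromomagnesium (3S)-2-methyl-3-(prop-1-en-2-yl)cyclopent-1-en-1-olate F5 and the ketone (2S,3S)-2-methyl-2-(prop-2-en-1-yl)-3-(prop-1-en-2-yl)cyclopentan-1-one F6. Step 2 on the racemate gives 6 together with (3aS,7aS)-4,4,7a-trimethyloctahydro-1H-inden-1-one F7, and preparative chromatography on a chiral stationary phase (supercritical CO2) separates 6 from F7.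

Further compounds
F1 | step 6 | (E)-1-[(3aR,7aR)-1-hydroxy-4,4,7a-trimethyloctahydro-1H-inden-1-yl]-4-methyl-6-(triethylsilyloxy)hex-4-en-1-yl 2,4,6-triisopropylbenzoate (mixture at the two carbinol carbons) | OC1(C(CC/C(C)=C/CO[Si](CC)(CC)CC)OC(=O)c3c(C(C)C)cc(C(C)C)cc3C(C)C)CC[C@@H]2C(C)(C)CCC[C@@]12C
F2 | step 6 | (E)-1-[(3aR,7aR)-1-hydroxy-4,4,7a-trimethyloctahydro-1H-inden-1-yl]-4-methyl-6-(triethylsilyloxy)hex-4-en-1-ol (mixture at the two carbinol carbons) | OC1(C(O)CC/C(C)=C/CO[Si](CC)(CC)CC)CC[C@@H]2C(C)(C)CCC[C@@]12C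
F3 | step 6 | (E)-1-[(3aR,7aR)-1-hydroxy-4,4,7a-trimethyloctahydro-1H-inden-1-yl]-4-methyl-6-(triethylsilyloxy)hex-4-en-1-yl methanesulfonate (mixture at the two carbinol carbons) | OC1(C(OS(C)(=O)=O)CC/C(C)=C/CO[Si](CC)(CC)CC)CC[C@@H]2C(C)(C)CCC[C@@]12C
F4 | step 2 | (2R,3S)-3-(2-chloropropan-2-yl)-2-methyl-2-(prop-2-en-1-yl)cyclopentan-1-one | O=C1CC[C@H](C(C)(C)Cl)[C@@]1(C)CC=C
F5 | step 1 | bromomagnesium (3S)-2-methyl-3-(prop-1-en-2-yl)cyclopent-1-en-1-olate | CC(=C)[C@@H]1CCC(O[Mg]Br)=C1C
F6 | step 1 | (2S,3S)-2-methyl-2-(prop-2-en-1-yl)-3-(prop-1-en-2-yl)cyclopentan-1-one | O=C1CC[C@@H](C(C)=C)[C@]1(C)CC=C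
F7 | step 1 | (3aS,7aS)-4,4,7a-trimethyloctahydro-1H-inden-1-one | O=C1CC[C@H]2C(C)(C)CCC[C@]12C
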